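Everything rests on cutting ring A of the 4'-methoxyflavone half at C7–C8 and C4a–C5. That ring is a phloroglucinol: C5–C6–C7 equal one malonyl unit, C4a and C8a already belong to ring C, and C8, which bears C6 of the second flavone, is a benzylic carbon next to a pyranone. The precursor is therefore a 6-(4-methoxyphenyl)-4-pyranone carrying at C2 a CH2 group bound to C6 of a finished, benzyl-protected 7-methoxyflavone. In one operation its silyl dienol ether takes up malonyl dichloride, both bonds form, ring A appears as the free 5,7-diol, and the 6,8''-linkage is fixed without any biaryl coupling. Hydrogenolysis then ends the synthesis.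

Key step: step 11

Assumption: the target is drawn without a descriptor for the hindered C6–C8'' axis. The racemic mixture of atropisomers is therefore taken as the goal, and no step controls the axis.

Terms: half 1 is the 5,7-dihydroxy-4'-methoxyflavone unit, linked at C8. Half 2 is the 5,4'-dihydroxy-7-methoxyflavone unit, linked at C6.

Design remarks:
- O5 and O4' of half 2 are both carried as benzyl ethers, so the end-game is a neutral hydrogenolysis.
- No Lewis acid or benzyl cation then meets the nucleophilic C6 of the new ring A, and no methyl ether has to be told apart from another.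
- The free 5-OH needed for the allyl ether comes directly from a symmetrical 2,6-dihydroxyacetophenone. No selective demethylation beside a benzyl ether is needed.

Step 1
Reactants: 1 2',6'-dihydroxy-4'-methoxyacetophenone; 2 4-(benzyloxy)benzoyl chloride
Product: 3 1-[4-(benzyloxy)phenyl]-3-(2,6-dihydroxy-4-methoxyphenyl)propane-1,3-dione
Conditions: LiHMDS (4.2 equiv), THF, -78 to -10 °C; 2 (1.0 equiv), -78 °C to rt; aq HCl
Reagents that add atoms: none
Why: Baker–Venkataraman-type direct C-aroylation, in which the ketone enolate carbon of the trilithio polyanion of 1 is far more nucleophilic than the two lithium phenoxides and the fourth equivalent of base takes up the acidic proton of the diketone as it forms.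

Step 2
Reactants: 3 1-[4-(benzyloxy)phenyl]-3-(2,6-dihydroxy-4-methoxyphenyl)propane-1,3-dione
Product: 4 4'-benzyloxy-5-hydroxy-7-methoxyflavone
Conditions: AcOH, cat. H2SO4, 95 °C
Reagents that add atoms: none
Why: Acid-catalysed cyclodehydration of a 1-(2-hydroxyaryl)-1,3-diketone to a flavone, where the two phenols of 3 are equivalent so only one flavone can form, the second phenol ends as the chelated 5-OH, and the aryl benzyl ether tolerates the dilute acid.

Step 3
Reactants: 4 4'-benzyloxy-5-hydroxy-7-methoxyflavone; 5 allyl bromide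
Product: 6 5-allyloxy-4'-benzyloxy-7-methoxyflavone
Conditions: K2CO3, DMF, 60 °C
Reagents that add atoms: none
Why: Williamson ether synthesis, in which the chelated 5-OH is the only acidic group left and is alkylated by the reactive allylic halide on warming in a dipolar aprotic solvent.

Step 4
Reactants: 6 5-allyloxy-4'-benzyloxy-7-methoxyflavone
Product: 7 6-allyl-4'-benzyloxy-5-hydroxy-7-methoxyflavone
Conditions: PhNEt2, 205 °C, argon, sealed tube
Reagents that add atoms: none
Why: Aromatic Claisen rearrangement ([3,3]-sigmatropic shift), in which one ortho position of O5 is the ring-fusion carbon C4a, so the allyl group can only be delivered to C6, and enolisation of the dienone to the chelated phenol ends the sequence there.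

Step 5
Reactants: 7 6-allyl-4'-benzyloxy-5-hydroxy-7-methoxyflavone
Product: 8 6-allyl-5,4'-bis(benzyloxy)-7-methoxyflavone
Conditions: BnBr, Cs2CO3, cat. n-Bu4NI, DMF, 70 °C
Reagents that add atoms: benzyl bromide, BrCc1ccccc1
Why: Williamson ether synthesis, where the caesium phenoxide and in situ benzyl iodide overcome the low reactivity of the hindered, hydrogen-bonded 5-OH.

Step 6
Reactants: 8 6-allyl-5,4'-bis(benzyloxy)-7-methoxyflavone
Product: 9 2-[5,4'-bis(benzyloxy)-7-methoxyflavon-6-yl]acetaldehyde
Conditions: cat. OsO4, NaIO4, 2,6-lutidine, dioxane–H2O, rt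
Reagents that add atoms: osmium tetroxide, O=[Os](=O)(=O)=O (delivers the oxygen); sodium periodate, [Na+].[O-]I(=O)(=O)=O (terminal oxidant that refills it)
Why: Lemieux–Johnson cleavage, in which the monosubstituted alkene is dihydroxylated much faster than the electron-poor trisubstituted C2=C3 bond of the chromone and 2,6-lutidine suppresses side reactions of the enolisable aldehyde.

Step 7
Reactants: 9 2-[5,4'-bis(benzyloxy)-7-methoxyflavon-6-yl]acetaldehyde
Product: 10 2-[5,4'-bis(benzyloxy)-7-methoxyflavon-6-yl]acetic acid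
Conditions: NaClO2, NaH2PO4, 2-methyl-2-butene (excess), t-BuOH–THF–H2O, 0 °C to rt
Reagents that add atoms: sodium chlorite, [Na+].[O-]Cl=O
Why: Pinnick oxidation, which is chemoselective for the aldehyde while the excess alkene traps hypochlorous acid before it can chlorinate C8 of the alkoxy-rich arene.

Step 8
Reactants: 10 2-[5,4'-bis(benzyloxy)-7-methoxyflavon-6-yl]acetic acid
Product: 12 2-[5,4'-bis(benzyloxy)-7-methoxyflavon-6-yl]-N-methoxy-N-methylacetamide, via acylimidazole 11 (not isolated)
Conditions: CDI, THF, rt; then MeNH(OMe)·HCl, rt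
Reagents that add atoms: N,O-dimethylhydroxylamine hydrochloride, CNOC.Cl; 1,1'-carbonyldiimidazole, O=C(n1ccnc1)n1ccnc1 (its imidazolyl group stays only in intermediate 11)
Why: Weinreb amide formation by carboxyl activation as the acylimidazole and aminolysis, under near-neutral conditions that leave the benzyl ethers and the chromone intact.

Step 9
Reactants: 12 2-[5,4'-bis(benzyloxy)-7-methoxyflavon-6-yl]-N-methoxy-N-methylacetamide; 13 1-(4-methoxyphenyl)butane-1,3-dione
Product: 14 1-[5,4'-bis(benzyloxy)-7-methoxyflavon-6-yl]-6-(4-methoxyphenyl)hexane-2,4,6-trione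
Conditions: 13 (1.8 equiv), LDA (3.5 equiv), THF, 0 °C; 12, -78 to -20 °C; cold 1 M HCl
Reagents that add atoms: none
Why: Claisen-type acylation of a 1,3-diketone dianion at its terminal carbon with a Weinreb amide, whose chelated tetrahedral adduct survives until the quench so the acidic triketone never meets the dianion, only a small excess of dianion is needed, and the amide CH2 is less acidic than that of an ester.

Step 10
Reactants: 14 1-[5,4'-bis(benzyloxy)-7-methoxyflavon-6-yl]-6-(4-methoxyphenyl)hexane-2,4,6-trione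
Product: 15 2-{[5,4'-bis(benzyloxy)-7-methoxyflavon-6-yl]methyl}-6-(4-methoxyphenyl)-4H-pyran-4-one
Conditions: TFA, CH2Cl2, rt
Reagents that add atoms: none
Why: Acid-catalysed cyclodehydration of a 1,3,5-triketone to a 4-pyranone, where either terminal enol oxygen attacking the other terminal carbonyl gives the same 2,6-disubstituted ring and acid avoids the base-induced aldol closure to a resorcinol.

Step 11
Reactants: 15 2-{[5,4'-bis(benzyloxy)-7-methoxyflavon-6-yl]methyl}-6-(4-methoxyphenyl)-4H-pyran-4-one; 16 malonyl dichloride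
Product: 20 8-[5,4'-bis(benzyloxy)-7-methoxyflavon-6-yl]-5,7-dihydroxy-4'-methoxyflavone, via silyl dienol ether 17 (not isolated), via keto acid chloride 18 (not isolated), via dienylketene 19 (not isolated)
Conditions: LiHMDS (1.1 equiv), THF, -78 °C; Me3SiCl, -78 to 0 °C; volatiles removed in vacuo; 16 (1.0 equiv), CH2Cl2, -78 °C to reflux; MeOH, aq NaHCO3
Reagents that add atoms: chlorotrimethylsilane, C[Si](C)(C)Cl (its silyl group stays only in intermediate 17)
Why: Proposed new method: LiHMDS removes a proton from the CH2 between pyranone C2 and the aryl ring and O-silylation gives the 2-arylmethylidene-4-silyloxy-2H-pyran 17, an anhydrobase whose exocyclic carbon attacks one acyl chloride of 16 because this restores an aromatic 4-silyloxypyrylium ion, which sheds Me3SiCl to give 18 (bond C7–C8). On warming, 18 should lose HCl and enolise to dienylketene 19, whose two ends are the ketene carbon and pyranone C3. Ring A then closes as a six-membered carbocycle by thermal 6π electrocyclisation (bond C4a–C5), and tautomerisation of the cyclohexadienone gives the 5,7-diol without creating any stereocentre. The closest known reactions are the annulations of ketones and silyl enol ethers with malonyl dichloride to 4-hydroxy-2-pyranones and acylphloroglucinols, and the dienylketene closure of the Danheiser benzannulation. The step needs C- rather than O-acylation and a 1,3-C,C-bis-nucleophile: silicon masks O4, the symmetry of 16 means that a first attack through C3 followed by closure at the exocyclic carbon would build the same ring, and after either first acylation only one carbon lies within six-membered reach. Removing HN(SiMe3)2 before 16 is added, using one equivalent of 16, and separating the cold acylation from the warm HCl loss should protect the reagent, the silyl ether and the new phenols from side acylation.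

Step 12
Reactants: 20 8-[5,4'-bis(benzyloxy)-7-methoxyflavon-6-yl]-5,7-dihydroxy-4'-methoxyflavone
Product: 21 8-(5,4'-dihydroxy-7-methoxyflavon-6-yl)-5,7-dihydroxy-4'-methoxyflavone (CNP0253922.0)
Conditions: H2 (1 atm), Pd/C, THF–MeOH, rt
Reagents that add atoms: none
Why: Catalytic hydrogenolysis of aryl benzyl ethers, whose neutral conditions leave both methyl ethers, the phenols and the two chromone C2=C3 bonds untouched at one atmosphere.

Compound list
1 | 2',6'-dihydroxy-4'-methoxyacetophenone | CC(=O)c1c(O)cc(OC)cc1O | starting material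
2 | 4-(benzyloxy)benzoyl chloride | O=C(Cl)c1ccc(OCc2ccccc2)cc1 | starting material
3 | 1-[4-(benzyloxy)phenyl]-3-(2,6-dihydroxy-4-methoxyphenyl)propane-1,3-dione | COc1cc(O)c(C(=O)CC(=O)c2ccc(OCc3ccccc3)cc2)c(O)c1 | intermediate
4 | 4'-benzyloxy-5-hydroxy-7-methoxyflavone | COc1cc(O)c2c(=O)cc(-c3ccc(OCc4ccccc4)cc3)oc2c1 | intermediate
5 | allyl bromide | C=CCBr | starting material
6 | 5-allyloxy-4'-benzyloxy-7-methoxyflavone | C=CCOc1cc(OC)cc2oc(-c3ccc(OCc4ccccc4)cc3)cc(=O)c12 | intermediate
7 | 6-allyl-4'-benzyloxy-5-hydroxy-7-methoxyflavone | C=CCc1c(OC)cc2oc(-c3ccc(OCc4ccccc4)cc3)cc(=O)c2c1O | intermediate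
8 | 6-allyl-5,4'-bis(benzyloxy)-7-methoxyflavone | C=CCc1c(OC)cc2oc(-c3ccc(OCc4ccccc4)cc3)cc(=O)c2c1OCc5ccccc5 | intermediate
9 | 2-[5,4'-bis(benzyloxy)-7-methoxyflavon-6-yl]acetaldehyde | O=CCc1c(OC)cc2oc(-c3ccc(OCc4ccccc4)cc3)cc(=O)c2c1OCc5ccccc5 | intermediate
10 | 2-[5,4'-bis(benzyloxy)-7-methoxyflavon-6-yl]acetic acid | O=C(O)Cc1c(OC)cc2oc(-c3ccc(OCc4ccccc4)cc3)cc(=O)c2c1OCc5ccccc5 | intermediate
11 | 1-{2-[5,4'-bis(benzyloxy)-7-methoxyflavon-6-yl]acetyl}imidazole (not isolated) | O=C(Cc1c(OC)cc2oc(-c3ccc(OCc4ccccc4)cc3)cc(=O)c2c1OCc5ccccc5)n6ccnc6 | intermediate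
12 | 2-[5,4'-bis(benzyloxy)-7-methoxyflavon-6-yl]-N-methoxy-N-methylacetamide | CON(C)C(=O)Cc1c(OC)cc2oc(-c3ccc(OCc4ccccc4)cc3)cc(=O)c2c1OCc5ccccc5 | intermediate
13 | 1-(4-methoxyphenyl)butane-1,3-dione | COc1ccc(C(=O)CC(C)=O)cc1 | starting material
14 | 1-[5,4'-bis(benzyloxy)-7-methoxyflavon-6-yl]-6-(4-methoxyphenyl)hexane-2,4,6-trione (drawn as the triketo tautomer) | COc1ccc(C(=O)CC(=O)CC(=O)Cc2c(OC)cc3oc(-c4ccc(OCc5ccccc5)cc4)cc(=O)c3c2OCc6ccccc6)cc1 | intermediate
15 | 2-{[5,4'-bis(benzyloxy)-7-methoxyflavon-6-yl]methyl}-6-(4-methoxyphenyl)-4H-pyran-4-one | COc1ccc(-c2cc(=O)cc(Cc3c(OC)cc4oc(-c5ccc(OCc6ccccc6)cc5)cc(=O)c4c3OCc7ccccc7)o2)cc1 | intermediate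
16 | malonyl dichloride | O=C(Cl)CC(=O)Cl | starting material
17 | 2-{[5,4'-bis(benzyloxy)-7-methoxyflavon-6-yl]methylidene}-6-(4-methoxyphenyl)-4-(trimethylsilyloxy)-2H-pyran (not isolated; exocyclic alkene geometry not fixed) | COc1ccc(C2=CC(O[Si](C)(C)C)=CC(=Cc3c(OC)cc4oc(-c5ccc(OCc6ccccc6)cc5)cc(=O)c4c3OCc7ccccc7)O2)cc1 | intermediate
18 | 4-[5,4'-bis(benzyloxy)-7-methoxyflavon-6-yl]-4-[6-(4-methoxyphenyl)-4-oxo-4H-pyran-2-yl]-3-oxobutanoyl chloride (not isolated; racemic, centre lost on enolisation) | COc1ccc(-c2cc(=O)cc(C(C(=O)CC(=O)Cl)c3c(OC)cc4oc(-c5ccc(OCc6ccccc6)cc5)cc(=O)c4c3OCc7ccccc7)o2)cc1 | intermediate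
19 | 4-[5,4'-bis(benzyloxy)-7-methoxyflavon-6-yl]-3-hydroxy-4-[6-(4-methoxyphenyl)-4-oxo-4H-pyran-2-yl]buta-1,3-dien-1-one (not isolated; enol geometry interconverts by tautomerism) | COc1ccc(-c2cc(=O)cc(C(=C(O)C=C=O)c3c(OC)cc4oc(-c5ccc(OCc6ccccc6)cc5)cc(=O)c4c3OCc7ccccc7)o2)cc1 | intermediate
20 | 8-[5,4'-bis(benzyloxy)-7-methoxyflavon-6-yl]-5,7-dihydroxy-4'-methoxyflavone | COc1ccc(-c2cc(=O)c3c(O)cc(O)c(-c4c(OC)cc5oc(-c6ccc(OCc7ccccc7)cc6)cc(=O)c5c4OCc8ccccc8)c3o2)cc1 | intermediate
21 | 8-(5,4'-dihydroxy-7-methoxyflavon-6-yl)-5,7-dihydroxy-4'-methoxyflavone (CNP0253922.0) | COc1ccc(-c2cc(=O)c3c(O)cc(O)c(-c4c(OC)cc5oc(-c6ccc(O)cc6)cc(=O)c5c4O)c3o2)cc1 | target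

Total step count: 12. Longest linear sequence: 12 steps (1 to 21). Compounds 2, 5, 13 and 16 are bought and enter directly.

Steps most likely to fail

Step 11. The exocyclic carbon is crowded and may resist acylation. Protodesilylation back to the pyranone, self-condensation of the malonyl reagent, or acylation of the newly formed phenols could then take over. The fallback gives up the annulation and makes the C6–C8'' bond by Suzuki–Miyaura coupling of two finished flavones, which is known chemistry for biflavones and for di-ortho-substituted partners. It sets out from 4 and returns at 21.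
- Iodination of 4 ortho to the free 5-OH with benzyltrimethylammonium dichloroiodate and CaCO3 in CH2Cl2–MeOH should give 4'-benzyloxy-5-hydroxy-6-iodo-7-methoxyflavone F1. Benzylation as in step 5 gives 5,4'-bis(benzyloxy)-6-iodo-7-methoxyflavone F2.
- Commercial acacetin (COc1ccc(-c2cc(=O)c3c(O)cc(O)cc3o2)cc1) is dibenzylated with BnBr and Cs2CO3 in DMF to 5,7-bis(benzyloxy)-4'-methoxyflavone F3.
- F3 is iodinated at C8 with I2 and AgO2CCF3 in CH2Cl2 to 5,7-bis(benzyloxy)-8-iodo-4'-methoxyflavone F4.
- Miyaura borylation of F4 (B2pin2, PdCl2(dppf), KOAc, dioxane, 90 °C) gives 5,7-bis(benzyloxy)-4'-methoxyflavone-8-boronic acid pinacol ester F5.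
- Coupling of F2 with F5 (Pd2(dba)3, SPhos, K3PO4, toluene–H2O, 100 °C) should give 8-[5,4'-bis(benzyloxy)-7-methoxyflavon-6-yl]-5,7-bis(benzyloxy)-4'-methoxyflavone F6.
- Hydrogenolysis of F6 under the conditions of step 12 gives 21.

Step 9. Proton transfer from the CH2 of amide 12 to the strongly basic dianion, or attack of the dianion on ring C of half 2, may outrun the acylation. The fallback works without strong base in the presence of the flavone. It sets out from 10 and returns at 14.
- Oxalyl chloride and catalytic DMF in CH2Cl2 should turn 10 into 2-[5,4'-bis(benzyloxy)-7-methoxyflavon-6-yl]acetyl chloride F7.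
- Separately, 13 is silylated with Me3SiCl and Et3N to 1-(4-methoxyphenyl)-3-(trimethylsilyloxy)but-2-en-1-one F8.
- F8 is then treated with LDA and Me3SiCl to give 1-(4-methoxyphenyl)-1,3-bis(trimethylsilyloxy)buta-1,3-diene F9.
- The terminal carbon of F9 is acylated by F7 in CH2Cl2 from -78 °C to rt (Mukaiyama-type acylation of a 1,3-bis-silyl dienol ether). Mild acidic work-up gives 14.

Step 4. At about 200 °C part of the allyl group may travel on to C8 by a Cope shift of the dienone before it enolises, or the sparingly soluble flavone may decompose. The fallback installs the two-carbon side chain by cross-coupling. It sets out from 4, returns at 9, and also bypasses steps 3, 5 and 6.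
- Iodide F2, made from 4 by way of F1 as described for step 11, is coupled with commercial (E)-2-(2-ethoxyvinyl)-4,4,5,5-tetramethyl-1,3,2-dioxaborolane (Pd(OAc)2, SPhos, K3PO4, dioxane–H2O, 80 °C, Suzuki–Miyaura). This should give 5,4'-bis(benzyloxy)-6-[(E)-2-ethoxyvinyl]-7-methoxyflavone F10.
- Hydrolysis of the enol ether with dilute HCl in THF gives aldehyde 9.

Further compounds
F1 | step 11 | 4'-benzyloxy-5-hydroxy-6-iodo-7-methoxyflavone | COc1cc2oc(-c3ccc(OCc4ccccc4)cc3)cc(=O)c2c(O)c1I
F2 | step 11 | 5,4'-bis(benzyloxy)-6-iodo-7-methoxyflavone | COc1cc2oc(-c3ccc(OCc4ccccc4)cc3)cc(=O)c2c(OCc5ccccc5)c1I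
F3 | step 11 | 5,7-bis(benzyloxy)-4'-methoxyflavone | COc1ccc(-c2cc(=O)c3c(OCc4ccccc4)cc(OCc5ccccc5)cc3o2)cc1
F4 | step 11 | 5,7-bis(benzyloxy)-8-iodo-4'-methoxyflavone | COc1ccc(-c2cc(=O)c3c(OCc4ccccc4)cc(OCc5ccccc5)c(I)c3o2)cc1
F5 | step 11 | 5,7-bis(benzyloxy)-4'-methoxyflavone-8-boronic acid pinacol ester | COc1ccc(-c2cc(=O)c3c(OCc4ccccc4)cc(OCc5ccccc5)c(B6OC(C)(C)C(C)(C)O6)c3o2)cc1
F6 | step 11 | 8-[5,4'-bis(benzyloxy)-7-methoxyflavon-6-yl]-5,7-bis(benzyloxy)-4'-methoxyflavone | COc1ccc(-c2cc(=O)c3c(OCc4ccccc4)cc(OCc5ccccc5)c(-c6c(OC)cc7oc(-c8ccc(OCc9ccccc9)cc8)cc(=O)c7c6OCc4ccccc4)c3o2)cc1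
F7 | step 9 | 2-[5,4'-bis(benzyloxy)-7-methoxyflavon-6-yl]acetyl chloride | COc1cc2oc(-c3ccc(OCc4ccccc4)cc3)cc(=O)c2c(OCc5ccccc5)c1CC(=O)Cl
F8 | step 9 | 1-(4-methoxyphenyl)-3-(trimethylsilyloxy)but-2-en-1-one (enol ether geometry not fixed) | COc1ccc(C(=O)C=C(C)O[Si](C)(C)C)cc1
F9 | step 9 | 1-(4-methoxyphenyl)-1,3-bis(trimethylsilyloxy)buta-1,3-diene (enol ether geometry not fixed) | COc1ccc(C(O[Si](C)(C)C)=CC(=C)O[Si](C)(C)C)cc1
F10 | step 4 | 5,4'-bis(benzyloxy)-6-[(E)-2-ethoxyvinyl]-7-methoxyflavone | COc1cc2oc(-c3ccc(OCc4ccccc4)cc3)cc(=O)c2c(OCc5ccccc5)c1/C=C/OCC
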